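**Retrosynthetic overview**

- The target is reached by oxidation of the C18 primary alcohol of the intact bicycle, so no C–H oxidation is needed after ring formation.
- Both rings come from one cationic cascade of an acyclic C20 chain (labdane numbering throughout). A C4 cation is generated from an (R)-2,2-disubstituted oxirane, so the oxygen ends on C18 and C3 stays CH2. Ring A closes first (C4–C5), then ring B (C9–C10), and loss of Me3Si+ from a (Z)-allylsilane gives the 8(17)-olefin. This is the same cation and chair–chair fold as in the enzymatic cyclisation of geranylgeranyl diphosphate.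
- The oxirane comes from a methyl ketone by asymmetric methylene transfer; the C8=C9 allylsilane comes from a 1,1-dibromoalkene by two stereodefined Negishi couplings.
- Fragments: (S)-citronellol supplies C9–C15 and the C13 stereocentre; hept-1-en-6-yne supplies C1–C7, C4, C19 and C20 through Zr-catalysed carboalumination and Wacker oxidation.
- All four ring stereocentres (C4, C5, C9, C10) are set in the cascade from the single oxirane stereocentre.

Assumption: the SMILES is taken literally, i.e. (4R,5R,9S,10R,13S)-15-acetoxylabd-8(17)-en-18-oic acid with the carboxyl equatorial; the sense of induction of the LaLi3(binaphthoxide)3 catalyst in step 8 is assigned by analogy, and the antipodal BINOL is used if it proves opposite.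

**Route**

Step 1
Reactants: 1 (S)-(−)-citronellol
Product: 2 (3S)-3,7-dimethyloct-6-en-1-yl acetate
Conditions: Ac2O, pyridine, DMAP (cat.), CH2Cl2, 0 °C → rt
Reagents that add atoms: acetic anhydride, CC(=O)OC(C)=O
Why: DMAP-catalysed O-acylation of the primary alcohol; the future C13 stereocentre is bought in and not touched.

Step 2
Reactants: 2 (3S)-3,7-dimethyloct-6-en-1-yl acetate
Product: 3 (3S)-3-methyl-6-oxohexyl acetate
Conditions: O3, CH2Cl2/MeOH, −78 °C; then Me2S
Reagents that add atoms: ozone, [O-][O+]=O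
Why: ozonolysis with reductive work-up cleaves the only olefin to the aldehyde (future C9); the stereocentre is γ to the carbonyl and cannot epimerise.

Step 3
Reactants: 3 (3S)-3-methyl-6-oxohexyl acetate
Product: 4 (3S)-7,7-dibromo-3-methylhept-6-en-1-yl acetate
Conditions: CBr4, PPh3, Zn, CH2Cl2, 0 °C → rt
Reagents that add atoms: carbon tetrabromide, BrC(Br)(Br)Br
Why: Ramirez (Corey–Fuchs) dibromo-olefination adds C8 with two C–Br bonds that differ in reactivity (trans versus cis to the chain).

Step 4
Reactants: 5 hept-1-en-6-yne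
Product: 8 (3E)-4-methylnona-3,8-dien-1-ol, via alkenyldimethylalane 6 (not isolated), via lithium alkenylalanate 7 (not isolated)
Conditions: Me3Al, Cp2ZrCl2 (cat.), CH2Cl2, 0 °C → rt; n-BuLi, THF/hexane, −78 °C; oxirane, −78 → 0 °C; aq. HCl
Reagents that add atoms: trimethylaluminium, C[Al](C)C; oxirane, C1CO1
Why: Negishi Zr-catalysed carboalumination adds Me–Al syn across the alkyne only (≥98% E, the C5=C10 geometry), and the alanate opens oxirane with retention; the terminal alkene is inert.

Step 5
Reactants: 8 (3E)-4-methylnona-3,8-dien-1-ol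
Product: 9 (6E)-9-hydroxy-6-methylnon-6-en-2-one
Conditions: PdCl2 (10 mol%), CuCl, O2 (1 atm), DMF/H2O, rt
Reagents that add atoms: water, O
Why: Tsuji–Wacker oxidation converts only the monosubstituted olefin, with Markovnikov selectivity, into the methyl ketone (C4 and C19); the trisubstituted olefin does not react.

Step 6
Reactants: 9 (6E)-9-hydroxy-6-methylnon-6-en-2-one
Product: 10 (6E)-9-iodo-6-methylnon-6-en-2-one
Conditions: I2, PPh3, imidazole, CH2Cl2, 0 °C
Reagents that add atoms: iodine, II
Why: Appel-type iodination of the primary alcohol; the ketone and olefin are untouched.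

Step 7
Reactants: 10 (6E)-9-iodo-6-methylnon-6-en-2-one; 4 (3S)-7,7-dibromo-3-methylhept-6-en-1-yl acetate
Product: 13 (3S,6Z,10E)-3,11-dimethyl-15-oxo-7-[(trimethylsilyl)methyl]hexadeca-6,10-dien-1-yl acetate, via alkylzinc iodide 11 (not isolated), via Z-bromoalkene 12 (not isolated)
Conditions: Zn, LiCl, THF, 40 °C; 4, PdCl2[(2-Ph2PC6H4)2O] (3 mol%), THF, 23 °C; then Me3SiCH2MgCl + ZnCl2, Pd[P(t-Bu)3]2 (3 mol%), 23 °C
Reagents that add atoms: (trimethylsilyl)methylmagnesium chloride, C[Si](C)(C)C[Mg]Cl
Why: two Negishi couplings: the C–Br bond trans to the chain reacts first (trans-selective monoalkylation of a 1,1-dibromoalkene), and the remaining bromide is replaced with retention under the bulky phosphine, so C7 is trans and CH2SiMe3 cis to C11; the zinc reagents tolerate the ketone and acetate.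

Step 8
Reactants: 13 (3S,6Z,10E)-3,11-dimethyl-15-oxo-7-[(trimethylsilyl)methyl]hexadeca-6,10-dien-1-yl acetate
Product: 14 (3S,6Z,10E)-3,11-dimethyl-14-[(2R)-2-methyloxiran-2-yl]-7-[(trimethylsilyl)methyl]tetradeca-6,10-dien-1-yl acetate
Conditions: Me3S(O)I, NaH, THF; then 13, LaLi3[(R)-binaphthoxide]3 (5 mol%), [2,4,6-(MeO)3C6H2]3PO (5 mol%), 5 Å MS, THF, rt
Reagents that add atoms: trimethylsulfoxonium iodide, C[S+](C)(C)=O.[I-]
Why: catalytic asymmetric Corey–Chaykovsky epoxidation of a methyl ketone: the chiral La/Li binaphthoxide delivers the methylide to one carbonyl face and sets the (R)-oxirane carbon (future C4) under catalyst control, since the C13 centre is too remote to interfere.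

Step 9
Reactants: 14 (3S,6Z,10E)-3,11-dimethyl-14-[(2R)-2-methyloxiran-2-yl]-7-[(trimethylsilyl)methyl]tetradeca-6,10-dien-1-yl acetate
Product: 15 (13S)-18-hydroxylabd-8(17)-en-15-yl acetate
Conditions: MeAlCl2 (2.5 equiv), CH2Cl2, −78 °C; aq. HCl work-up
Reagents that add atoms: none
Why: Proposed new method: MeAlCl2 binds the oxirane oxygen and the tertiary C4–O bond ionises only as the C5=C10 olefin attacks anti to it (inversion at C4, so the (R)-oxirane fixes C4 and, through a chair–chair fold with the Al-bound oxymethyl arm pseudo-equatorial and the methyl axial, also C5 and C10), the C10 cation is taken by the (Z)-allylsilane through a chair that leaves the side chain equatorial at C9, and loss of Me3Si+ can only give the 8(17)-exocyclic olefin; the closest known reaction type is the Lewis-acid epoxy-polyene/allylsilane bicyclisation of trisubstituted 2,3-epoxides (and the epoxide–arene cyclialkylation of 2,2-disubstituted oxiranes), from which it differs in that the oxygen ends on exocyclic C18 and C3 stays CH2.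

Step 10
Reactants: 15 (13S)-18-hydroxylabd-8(17)-en-15-yl acetate
Product: 16 (13S)-15-acetoxylabd-8(17)-en-18-oic acid
Conditions: TEMPO (20 mol%), PhI(OAc)2 (2.5 equiv), MeCN/H2O 1:1, rt
Reagents that add atoms: water, O
Why: oxoammonium (TEMPO/PhI(OAc)2) oxidation takes the primary alcohol through the aldehyde hydrate to the acid; C4 is quaternary so nothing can epimerise, and the 1,1-disubstituted olefin and the acetate are inert.

**Compound list**

1 | (S)-(−)-citronellol, (3S)-3,7-dimethyloct-6-en-1-ol | CC(C)=CCC[C@H](C)CCO | starting material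
2 | (3S)-3,7-dimethyloct-6-en-1-yl acetate | CC(C)=CCC[C@H](C)CCOC(C)=O | intermediate
3 | (3S)-3-methyl-6-oxohexyl acetate | O=CCC[C@H](C)CCOC(C)=O | intermediate
4 | (3S)-7,7-dibromo-3-methylhept-6-en-1-yl acetate | BrC(Br)=CCC[C@H](C)CCOC(C)=O | intermediate
5 | hept-1-en-6-yne | C=CCCCC#C | starting material
6 | (E)-dimethyl(2-methylhepta-1,6-dien-1-yl)alane | C[Al](C)/C=C(\C)CCCC=C | intermediate
7 | lithium (E)-butyldimethyl(2-methylhepta-1,6-dien-1-yl)alanate | [Li+].CCCC[Al-](C)(C)/C=C(\C)CCCC=C | intermediate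
8 | (3E)-4-methylnona-3,8-dien-1-ol | OCC/C=C(\C)CCCC=C | intermediate
9 | (6E)-9-hydroxy-6-methylnon-6-en-2-one | CC(=O)CCC/C(C)=C/CCO | intermediate
10 | (6E)-9-iodo-6-methylnon-6-en-2-one | CC(=O)CCC/C(C)=C/CCI | intermediate
11 | [(3E)-4-methyl-8-oxonon-3-en-1-yl]zinc iodide | CC(=O)CCC/C(C)=C/CC[Zn]I | intermediate
12 | (3S,6Z,10E)-7-bromo-3,11-dimethyl-15-oxohexadeca-6,10-dien-1-yl acetate | CC(=O)CCC/C(C)=C/CC/C(Br)=C/CC[C@H](C)CCOC(C)=O | intermediate
13 | (3S,6Z,10E)-3,11-dimethyl-15-oxo-7-[(trimethylsilyl)methyl]hexadeca-6,10-dien-1-yl acetate | CC(=O)CCC/C(C)=C/CC/C(C[Si](C)(C)C)=C/CC[C@H](C)CCOC(C)=O | intermediate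
14 | (3S,6Z,10E)-3,11-dimethyl-14-[(2R)-2-methyloxiran-2-yl]-7-[(trimethylsilyl)methyl]tetradeca-6,10-dien-1-yl acetate | C[C@@]1(CCC/C(C)=C/CC/C(C[Si](C)(C)C)=C/CC[C@H](C)CCOC(C)=O)CO1 | intermediate
15 | (4R,5R,9S,10R,13S)-18-hydroxylabd-8(17)-en-15-yl acetate | C=C1CC[C@@H]2[C@](C)(CCC[C@@]2(C)CO)[C@H]1CC[C@H](C)CCOC(C)=O | intermediate
16 | (4R,5R,9S,10R,13S)-15-acetoxylabd-8(17)-en-18-oic acid | C=C1CC[C@@H]2[C@](C)(CCC[C@@]2(C)C(=O)O)[C@H]1CC[C@H](C)CCOC(C)=O | target

**Step count and risks**

Total step count: 10. Longest linear sequence: 7 (steps 1, 2, 3, 7, 8, 9, 10 from 1, or steps 4–10 from 5).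

The three steps most likely to fail:

Step 9 (the cascade). There are two real dangers. The Al-bound oxirane may undergo a hydride shift to the C18 aldehyde before ring A closes. The chair with the oxymethyl arm axial may compete, which would pass the oxirane chirality on to the antipodal decalin with the CH2OH on the wrong side; I expect the equatorial preference to be modest at best, and the two products are diastereomers that would have to be separated. The fallback sets out from 4 and comes back at 15. It moves the relay from C4 to a temporary C3 oxygen and lets olefin geometry fix C4. Hex-1-en-5-yne is taken through the chemistry of steps 4 and 6 to the dienol (3E)-4-methylocta-3,7-dien-1-ol F1 and the iodide (5E)-8-iodo-5-methylocta-1,5-diene F2. Zinc insertion and the two couplings of step 7 with 4 give the triene (3S,6Z,10E)-3,11-dimethyl-7-[(trimethylsilyl)methyl]pentadeca-6,10,14-trien-1-yl acetate F3. Cross-metathesis with methacrolein (second-generation Grubbs catalyst, CH2Cl2, 40 °C) gives the (E)-enal (3S,6Z,10E,14E)-3,11,15-trimethyl-16-oxo-7-[(trimethylsilyl)methyl]hexadeca-6,10,14-trien-1-yl acetate F4. NaBH4/CeCl3 gives the allylic alcohol (3S,6Z,10E,14E)-16-hydroxy-3,11,15-trimethyl-7-[(trimethylsilyl)methyl]hexadeca-6,10,14-trien-1-yl acetate F5. Sharpless epoxidation (Ti(OiPr)4, L-(+)-diethyl tartrate, t-BuOOH, −20 °C) gives the epoxy alcohol (3S,6Z,10E)-13-[(2S,3S)-3-(hydroxymethyl)-3-methyloxiran-2-yl]-3,11-dimethyl-7-[(trimethylsilyl)methyl]trideca-6,10-dien-1-yl acetate F6. MeAlCl2 at −78 °C then gives the diol (13S)-3β,18-dihydroxylabd-8(17)-en-15-yl acetate F7. Here the CH2OH that was trans on the E-olefin must end equatorial as C18, and the equatorial C3 oxygen fixes the chair, as in the classical 2,3-epoxide polyene cyclisations. Thiocarbonyldiimidazole closes the cyclic thionocarbonate (13S)-3β,18-(thiocarbonyldioxy)labd-8(17)-en-15-yl acetate F8. Bu3SnH/AIBN breaks only the secondary C3–O bond (Barton deoxygenation), and aqueous KF work-up frees the primary alcohol 15. This costs three more steps.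

Step 8 (asymmetric methylene transfer). The enantioselectivity on a purely aliphatic methyl ketone may be lower than needed, and the ylide may attack the acetate. The fallback sets out from 13 and comes back at 14, replacing asymmetric synthesis by resolution. Plain dimethylsulfoxonium methylide without catalyst gives the oxirane epimer mixture (3S,6Z,10E)-3,11-dimethyl-14-[(2RS)-2-methyloxiran-2-yl]-7-[(trimethylsilyl)methyl]tetradeca-6,10-dien-1-yl acetate F9. Azidolytic kinetic resolution with Me3SiN3 and the (salen)CrN3 complex of trivalent chromium (the enantiomer that consumes the (2S)-epimer) opens that epimer at its CH2 to the azido silyl ether (3S,6Z,10E,15S)-16-azido-3,11,15-trimethyl-7-[(trimethylsilyl)methyl]-15-[(trimethylsilyl)oxy]hexadeca-6,10-dien-1-yl acetate F10. It leaves 14, at most half of the material.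

Step 7 (second coupling). The silylmethyl coupling on the hindered Z-bromide may stall or erode the olefin geometry. The fallback sets out from 12, isolated after the first coupling, and comes back at 15. It drops silicon and lets the vinyl bromide end the cascade (vinyl halide terminator, then carbonyl methylenation). Step 8 conditions on 12 give the bromo-olefin oxirane (3S,6Z,10E)-7-bromo-3,11-dimethyl-14-[(2R)-2-methyloxiran-2-yl]tetradeca-6,10-dien-1-yl acetate F11. MeAlCl2 at −78 °C closes both rings onto the bromo-olefin, and aqueous work-up of the α-bromo cation gives the ketone (13S)-18-hydroxy-8-oxo-17-norlabdan-15-yl acetate F12. Non-basic methylenation (Zn, CH2Br2, TiCl4), which does not epimerise C9, gives 15.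

**Further compounds**

F1 | step 9 | (3E)-4-methylocta-3,7-dien-1-ol | OCC/C=C(\C)CCC=C
F2 | step 9 | (5E)-8-iodo-5-methylocta-1,5-diene | ICC/C=C(\C)CCC=C
F3 | step 9 | (3S,6Z,10E)-3,11-dimethyl-7-[(trimethylsilyl)methyl]pentadeca-6,10,14-trien-1-yl acetate | C=CCC/C(C)=C/CC/C(C[Si](C)(C)C)=C/CC[C@H](C)CCOC(C)=O
F4 | step 9 | (3S,6Z,10E,14E)-3,11,15-trimethyl-16-oxo-7-[(trimethylsilyl)methyl]hexadeca-6,10,14-trien-1-yl acetate | O=C/C(C)=C/CC/C(C)=C/CC/C(C[Si](C)(C)C)=C/CC[C@H](C)CCOC(C)=O
F5 | step 9 | (3S,6Z,10E,14E)-16-hydroxy-3,11,15-trimethyl-7-[(trimethylsilyl)methyl]hexadeca-6,10,14-trien-1-yl acetate | OC/C(C)=C/CC/C(C)=C/CC/C(C[Si](C)(C)C)=C/CC[C@H](C)CCOC(C)=O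
F6 | step 9 | (3S,6Z,10E)-13-[(2S,3S)-3-(hydroxymethyl)-3-methyloxiran-2-yl]-3,11-dimethyl-7-[(trimethylsilyl)methyl]trideca-6,10-dien-1-yl acetate | OC[C@]1(C)O[C@H]1CC/C(C)=C/CC/C(C[Si](C)(C)C)=C/CC[C@H](C)CCOC(C)=O
F7 | step 9 | (13S)-3β,18-dihydroxylabd-8(17)-en-15-yl acetate | C=C1CC[C@@H]2[C@](C)(CC[C@H](O)[C@@]2(C)CO)[C@H]1CC[C@H](C)CCOC(C)=O
F8 | step 9 | (13S)-3β,18-(thiocarbonyldioxy)labd-8(17)-en-15-yl acetate | C=C1CC[C@@H]2[C@](C)(CC[C@@H]3OC(=S)OC[C@@]23C)[C@H]1CC[C@H](C)CCOC(C)=O
F9 | step 8 | (3S,6Z,10E)-3,11-dimethyl-14-[(2RS)-2-methyloxiran-2-yl]-7-[(trimethylsilyl)methyl]tetradeca-6,10-dien-1-yl acetate | CC1(CCC/C(C)=C/CC/C(C[Si](C)(C)C)=C/CC[C@H](C)CCOC(C)=O)CO1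
F10 | step 8 | (3S,6Z,10E,15S)-16-azido-3,11,15-trimethyl-7-[(trimethylsilyl)methyl]-15-[(trimethylsilyl)oxy]hexadeca-6,10-dien-1-yl acetate | C[C@](CCC/C(C)=C/CC/C(C[Si](C)(C)C)=C/CC[C@H](C)CCOC(C)=O)(CN=[N+]=[N-])O[Si](C)(C)C
F11 | step 7 | (3S,6Z,10E)-7-bromo-3,11-dimethyl-14-[(2R)-2-methyloxiran-2-yl]tetradeca-6,10-dien-1-yl acetate | C[C@@]1(CCC/C(C)=C/CC/C(Br)=C/CC[C@H](C)CCOC(C)=O)CO1
F12 | step 7 | (13S)-18-hydroxy-8-oxo-17-norlabdan-15-yl acetate | O=C1CC[C@@H]2[C@](C)(CCC[C@@]2(C)CO)[C@H]1CC[C@H](C)CCOC(C)=O
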